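A direct plan would join the N-(furylacetyl)oxazolidinone A1 and vanillin acetate A2 in an auxiliary-controlled syn-aldol reaction to the open-chain aldol adduct A3, reduce and silylate it, turn the benzylic alcohol into the terminal ynol ether A4, and let Ph3PAuNTf2 convert the furan–yne into the phenolic dihydrobenzofuran A5. Its weakest steps would be these:
- The aldol reaction: the α-carbon of a heteroarylacetyl imide is doubly activated, so retro-aldol and epimerisation would leave the C2/C3 pair to chance, after several auxiliary-bound steps that give only an acyclic diol.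
- The bromination and double dehydrobromination that make the ynol ether: a furan, a methyl ester and an acidic furyl C–H would be exposed to Br2 and excess LiN(i-Pr)2, and the product would be fragile.
- The gold-catalysed arene construction: both rings of the core would be staked, at the latest and most precious stage, on an ester-deactivated furan and an ionisable benzylic ynol ether.

**Plan of the new route.** The target is read as a ring-contracted flavanone. The unit O1–C2(aryl)–C3, with a one-carbon group on C3 next to ring-fusion carbon C3a, is a 2-arylchroman-4-one whose carbonyl carbon C4 has been pushed out of the ring. The retrosynthesis therefore cuts C3–C3a (reverse 1,2-shift), then C2–aryl (chromone plus arylboronate), C5–CO2Me (aryl bromide plus CO) and the chromone C2 carbon. Ring A is bought, the pyranone ring is annulated, C2 is set by catalytic asymmetric 1,4-addition, and the dihydrofuran ring arises last by six-to-five contraction, which sets C3 from C2. No auxiliary, aldol, ynol ether or late arene synthesis occurs; the one protecting group (a pivalate) tunes the key step and leaves in the reduction.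

Key step: step 5

Remark: in step 4 the (S)-ligand is assumed, by analogy with aryl additions to cyclohexenone, to give the (2S)-flavanone; if the opposite sense were found, the (R)-ligand would be used.

Step 1
Reactants: 1 1-(2-hydroxy-3-methoxyphenyl)ethan-1-one
Product: 2 1-(5-bromo-2-hydroxy-3-methoxyphenyl)ethan-1-one
Conditions: NBS (1.05 equiv), MeCN, 0 °C → rt
Reagents that add atoms: N-bromosuccinimide, O=C1CCC(=O)N1Br
Why: Electrophilic aromatic bromination should go to C5, the only position para to the free phenol and also meta to the acetyl group, faster than to the positions activated by the methoxy group alone or to the ketone α-carbon.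

Step 2
Reactants: 2 1-(5-bromo-2-hydroxy-3-methoxyphenyl)ethan-1-one
Product: 4 6-bromo-8-methoxy-4H-chromen-4-one, via enaminone 3 (not isolated)
Conditions: Me2NCH(OMe)2 (2 equiv), toluene, 100 °C; evaporate; conc. HCl, CH2Cl2, 40 °C
Reagents that add atoms: N,N-dimethylformamide dimethyl acetal, COC(OC)N(C)C
Why: Condensation of the methyl ketone with the amide acetal gives enaminone 3, and acid then drives 6-endo addition of the phenol oxygen to the β-carbon with loss of dimethylamine (the standard enaminone route to chromones), which builds the pyranone ring without any stereocentre.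

Step 3
Reactants: 5 2-methoxy-4-(4,4,5,5-tetramethyl-1,3,2-dioxaborolan-2-yl)phenol
Product: 6 2-methoxy-4-(4,4,5,5-tetramethyl-1,3,2-dioxaborolan-2-yl)phenyl 2,2-dimethylpropanoate (pivalate)
Conditions: PivCl (1.2 equiv), Et3N (1.5 equiv), DMAP (5 mol %), CH2Cl2, 0 °C → rt
Reagents that add atoms: pivaloyl chloride, CC(C)(C)C(Cl)=O
Why: DMAP-catalysed esterification of the phenol leaves the pinacol boronate untouched, and the pivalate is chosen because it withstands acid, makes its ring a poor migrating group in step 5 and is cleaved by hydride in step 6.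

Step 4
Reactants: 4 6-bromo-8-methoxy-4H-chromen-4-one; 6 2-methoxy-4-(4,4,5,5-tetramethyl-1,3,2-dioxaborolan-2-yl)phenyl pivalate
Product: 7 4-[(2S)-6-bromo-8-methoxy-4-oxo-3,4-dihydro-2H-chromen-2-yl]-2-methoxyphenyl pivalate ((S)-flavanone)
Conditions: [Rh(OH)(cod)]2 (2.5 mol %), (S)-MeO-F12-BIPHEP [(S)-2,2'-bis[bis(3,4,5-trifluorophenyl)phosphino]-6,6'-dimethoxy-1,1'-biphenyl] (5.5 mol %), 6 (2 equiv), KHCO3 (0.2 equiv), toluene–H2O (10:1), 40 °C
Reagents that add atoms: none
Why: Rhodium-catalysed asymmetric 1,4-addition of an arylboron reagent to an enone (Hayashi–Miyaura reaction) as applied to chromones, in which the aryl group passes from boron to rhodium in Rh(OH)(bisphosphine), the chromone C2=C3 bond inserts into the Rh–aryl bond on the face left open by the C2-symmetric electron-poor ligand (setting C2 as S) and water releases the ketone, while the near-neutral medium should keep the flavanone from racemising by ring opening and monovalent rhodium leaves the aryl bromide and the pivalate alone.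

Step 5
Reactants: 7 4-[(2S)-6-bromo-8-methoxy-4-oxo-3,4-dihydro-2H-chromen-2-yl]-2-methoxyphenyl pivalate
Product: 10 methyl (2S,3S)-5-bromo-7-methoxy-2-[3-methoxy-4-(pivaloyloxy)phenyl]-2,3-dihydro-1-benzofuran-3-carboxylate, via enol ether 8 (not isolated), via trans-3-iodanyl ketal 9 (not isolated)
Conditions: PhI(OAc)2 (1.2 equiv), conc. H2SO4 (2 equiv), HC(OMe)3, 0 °C → rt; aq NaHCO3
Reagents that add atoms: trimethyl orthoformate, COC(OC)OC; water (work-up), O
Why: This is the oxidative 1,2-aryl shift of an aryl ketone with trivalent iodine in trimethyl orthoformate in its cyclic form, the known ring contraction of flavanones to trans-2-aryl-2,3-dihydrobenzofuran-3-carboxylates: acid and orthoformate turn 7 into enol ether 8, PhI(OAc)2 puts iodine on C3 and methanol on C4 to give ketal 9, and reductive loss of iodobenzene is coupled to migration of ring-A carbon C4a from C4 to C3, the resulting dimethoxycarbenium ion ending as the methyl ester. The five-membered ring O1–C2–C3–C3a–C7a is thus closed not by a cyclisation but by contraction of the six-membered ring, the C3–C3a bond forming as the C4–C4a bond breaks through an aryl-bridged (phenonium-like) transition state. C3 is controlled by C2: iodine adds to the face of 8 opposite the C2 aryl group and the shift displaces it with inversion, which leaves the expelled carbon (the ester) trans to the aryl group (2S,3S) while C2 itself is not touched. The step needs migration of ring A to beat migration of the C2 aryl group (isoflavone), elimination (flavone) and solvolysis at C3 (3-methoxyflavanone). In the diequatorial conformer of 9 the C4–C4a bond, and not the C2–aryl bond, is antiperiplanar to the C3–I bond, the migrating carbon carries the ortho ring oxygen and the two methoxy groups on C4 push the shift, whereas the pivalate makes the C2 aryl group a poor migrating group and a poor stabiliser of a C2 cation, which also guards against racemisation by ring opening. The aryl bromide and the pivalate should be inert to the acidic oxidant.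

Step 6
Reactants: 10 methyl (2S,3S)-5-bromo-7-methoxy-2-[3-methoxy-4-(pivaloyloxy)phenyl]-2,3-dihydro-1-benzofuran-3-carboxylate
Product: 11 4-[(2S,3R)-5-bromo-3-(hydroxymethyl)-7-methoxy-2,3-dihydro-1-benzofuran-2-yl]-2-methoxyphenol
Conditions: LiAlH4 (3 equiv), THF, 0 °C; aq KNaC4H4O6 (potassium sodium tartrate), pH about 6
Reagents that add atoms: none
Why: Hydride reduction with LiAlH4 converts the C3 methyl ester into CH2OH and cleaves the aryl pivalate in the same operation, and since addition to the ester at 0 °C is much faster than α-deprotonation, C3 should neither epimerise nor β-eliminate (its descriptor changes to R only by priority), C2 is untouched and the aryl bromide is inert at this temperature.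

Step 7
Reactants: 11 4-[(2S,3R)-5-bromo-3-(hydroxymethyl)-7-methoxy-2,3-dihydro-1-benzofuran-2-yl]-2-methoxyphenol
Product: 12 curlignan, methyl (2S,3R)-2-(4-hydroxy-3-methoxyphenyl)-3-(hydroxymethyl)-7-methoxy-2,3-dihydro-1-benzofuran-5-carboxylate
Conditions: Pd(OAc)2 (5 mol %), Xantphos (6 mol %), CO (1 atm), Et3N (3 equiv), MeOH–toluene (1:1), 70 °C
Reagents that add atoms: carbon monoxide, [C-]#[O+]; methanol, CO
Why: Palladium-catalysed methoxycarbonylation of an aryl bromide (oxidative addition of zerovalent palladium at C5–Br, CO insertion, methanolysis of the ArC(O)PdBr intermediate) installs the ester, the large excess of methanol outcompetes the substrate's own hydroxyl groups, and the weak amine base and moderate temperature should leave the p-hydroxybenzyl aryl ether at C2 closed, so both stereocentres are carried through unchanged.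

## Compound list

1 | 1-(2-hydroxy-3-methoxyphenyl)ethan-1-one | CC(=O)c1cccc(OC)c1O | starting material
2 | 1-(5-bromo-2-hydroxy-3-methoxyphenyl)ethan-1-one | CC(=O)c1cc(Br)cc(OC)c1O | intermediate
3 | (E)-1-(5-bromo-2-hydroxy-3-methoxyphenyl)-3-(dimethylamino)prop-2-en-1-one (formed in the flask) | CN(C)/C=C/C(=O)c1cc(Br)cc(OC)c1O | intermediate
4 | 6-bromo-8-methoxy-4H-chromen-4-one | O=c1ccoc2c(OC)cc(Br)cc12 | intermediate
5 | 2-methoxy-4-(4,4,5,5-tetramethyl-1,3,2-dioxaborolan-2-yl)phenol | COc1cc(B2OC(C)(C)C(C)(C)O2)ccc1O | starting material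
6 | 2-methoxy-4-(4,4,5,5-tetramethyl-1,3,2-dioxaborolan-2-yl)phenyl 2,2-dimethylpropanoate | COc1cc(B2OC(C)(C)C(C)(C)O2)ccc1OC(=O)C(C)(C)C | intermediate
7 | 4-[(2S)-6-bromo-8-methoxy-4-oxo-3,4-dihydro-2H-chromen-2-yl]-2-methoxyphenyl 2,2-dimethylpropanoate | O=C1C[C@@H](c3ccc(OC(=O)C(C)(C)C)c(OC)c3)Oc2c(OC)cc(Br)cc12 | intermediate
8 | 4-[(2S)-6-bromo-4,8-dimethoxy-2H-chromen-2-yl]-2-methoxyphenyl 2,2-dimethylpropanoate (enol ether, formed in the flask) | COC1=C[C@@H](c3ccc(OC(=O)C(C)(C)C)c(OC)c3)Oc2c(OC)cc(Br)cc12 | intermediate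
9 | 4-{(2R,3R)-3-[acetoxy(phenyl)-λ3-iodanyl]-6-bromo-4,4,8-trimethoxychroman-2-yl}-2-methoxyphenyl 2,2-dimethylpropanoate (2,3-trans; C2 spatially as in 7, its descriptor changes only because iodine raises the rank of C3; formed in the flask) | COC1(OC)[C@H](I(OC(C)=O)c3ccccc3)[C@@H](c3ccc(OC(=O)C(C)(C)C)c(OC)c3)Oc2c(OC)cc(Br)cc12 | intermediate
10 | methyl (2S,3S)-5-bromo-7-methoxy-2-[3-methoxy-4-(pivaloyloxy)phenyl]-2,3-dihydro-1-benzofuran-3-carboxylate (2,3-trans) | Brc1cc(OC)c2c(c1)[C@H](C(=O)OC)[C@@H](c1ccc(OC(=O)C(C)(C)C)c(OC)c1)O2 | intermediate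
11 | 4-[(2S,3R)-5-bromo-3-(hydroxymethyl)-7-methoxy-2,3-dihydro-1-benzofuran-2-yl]-2-methoxyphenol | Brc1cc(OC)c2c(c1)[C@H](CO)[C@@H](c1ccc(O)c(OC)c1)O2 | intermediate
12 | curlignan, methyl (2S,3R)-2-(4-hydroxy-3-methoxyphenyl)-3-(hydroxymethyl)-7-methoxy-2,3-dihydro-1-benzofuran-5-carboxylate | COC(=O)c1cc(OC)c2c(c1)[C@H](CO)[C@@H](c1ccc(O)c(OC)c1)O2 | target

Total step count: 7. Longest linear sequence: 6 steps (steps 1, 2, 4, 5, 6, 7); step 3 is a one-step side branch.

Steps most likely to fail:

1. Step 5 (ring contraction). Dehydrogenation to the flavone, shift of the C2 aryl group instead of ring A, or methoxylation at C3 may outrun the contraction. The fallback is a Wolff ring contraction, which sets out from 7 and returns at 10. Compound 7 would be acylated at C3 (LiN(SiMe3)2, THF, −78 °C, the enolate being kept cold to hold back ring opening; CF3CO2CH2CF3) to the 3-(trifluoroacetyl)flavanone F1. Detrifluoroacetylative diazo transfer (MsN3, Et3N, H2O, MeCN) would give the 3-diazoflavanone F2. Irradiation (≥300 nm) in MeOH would trigger the Wolff rearrangement, again moving C4a from C4 to C3, to the ketene F3. Methanol would trap it as the ester, expected rich in the cis isomer F4 by protonation anti to the aryl group. DBU in toluene would then equilibrate F4 to the more stable trans ester 10.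

2. Step 4 (asymmetric 1,4-addition). Slow transfer of the aryl group from the pinacol boronate, poor facial selectivity, or base-induced ring opening that erodes the optical purity may occur. The fallback makes the racemate and resolves it by asymmetric transfer hydrogenation; it sets out from 2 and returns at 7. Vanillin would be acylated (PivCl, Et3N, CH2Cl2) to 4-formyl-2-methoxyphenyl pivalate F5. Claisen–Schmidt condensation of F5 with 2 under BF3·OEt2 (dioxane, rt) would give the 2'-hydroxychalcone F6. NaOAc in refluxing EtOH would close F6 to the racemic flavanone F7. Transfer hydrogenation with RhCl(Cp*)[(R,R)-TsDPEN] (HCO2H/Et3N, EtOAc, rt), stopped near half conversion, is expected to consume the (2R)-enantiomer as the cis-(2R,4R)-flavan-4-ol F8 and leave (S)-flavanone 7, separable by chromatography.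

3. Step 7 (carbonylation of the unprotected bromide). Inhibition of the catalyst by the phenoxide, or opening of the C2–O1 bond by the para-phenoxide under base and heat, may occur. The fallback reverses the order of carbonylation and reduction; it sets out from 10 and returns at 12. Compound 10, with the phenol still masked, would be methoxycarbonylated under the conditions of step 7 to the diester F9. LiBH4 (THF, 0 °C) would reduce the aliphatic C3 ester in preference to the ring-conjugated C5 ester, which is deactivated by the para oxygen, to give O-pivaloyl curlignan F10. The pivalate of F10 would then be removed with catalytic NaOMe in MeOH at 0 °C, which is degenerate for the methyl ester, to give 12.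

## Further compounds

F1 | step 5 | 4-[(2S)-6-bromo-8-methoxy-4-oxo-3-(trifluoroacetyl)-3,4-dihydro-2H-chromen-2-yl]-2-methoxyphenyl pivalate (C3 epimers, enolised) | O=C1C(C(=O)C(F)(F)F)[C@@H](c3ccc(OC(=O)C(C)(C)C)c(OC)c3)Oc2c(OC)cc(Br)cc12
F2 | step 5 | 4-[(2R)-6-bromo-3-diazo-8-methoxy-4-oxo-3,4-dihydro-2H-chromen-2-yl]-2-methoxyphenyl pivalate (C2 spatially as in 7) | O=C1C(=[N+]=[N-])[C@@H](c3ccc(OC(=O)C(C)(C)C)c(OC)c3)Oc2c(OC)cc(Br)cc12
F3 | step 5 | 4-[(2R)-5-bromo-7-methoxy-3-(oxomethylidene)-2,3-dihydro-1-benzofuran-2-yl]-2-methoxyphenyl pivalate (ketene; C2 spatially as in 7) | Brc1cc(OC)c2c(c1)C(=C=O)[C@@H](c1ccc(OC(=O)C(C)(C)C)c(OC)c1)O2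
F4 | step 5 | methyl (2S,3R)-5-bromo-7-methoxy-2-[3-methoxy-4-(pivaloyloxy)phenyl]-2,3-dihydro-1-benzofuran-3-carboxylate (2,3-cis) | Brc1cc(OC)c2c(c1)[C@@H](C(=O)OC)[C@@H](c1ccc(OC(=O)C(C)(C)C)c(OC)c1)O2
F5 | step 4 | 4-formyl-2-methoxyphenyl 2,2-dimethylpropanoate | COc1cc(C=O)ccc1OC(=O)C(C)(C)C
F6 | step 4 | (E)-1-(5-bromo-2-hydroxy-3-methoxyphenyl)-3-[3-methoxy-4-(pivaloyloxy)phenyl]prop-2-en-1-one | COc1cc(/C=C/C(=O)c2cc(Br)cc(OC)c2O)ccc1OC(=O)C(C)(C)C
F7 | step 4 | racemic 4-(6-bromo-8-methoxy-4-oxo-3,4-dihydro-2H-chromen-2-yl)-2-methoxyphenyl pivalate | O=C1CC(c3ccc(OC(=O)C(C)(C)C)c(OC)c3)Oc2c(OC)cc(Br)cc12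
F8 | step 4 | 4-[(2R,4R)-6-bromo-4-hydroxy-8-methoxychroman-2-yl]-2-methoxyphenyl pivalate (2,4-cis) | O[C@@H]1C[C@H](c3ccc(OC(=O)C(C)(C)C)c(OC)c3)Oc2c(OC)cc(Br)cc12
F9 | step 7 | dimethyl (2S,3S)-7-methoxy-2-[3-methoxy-4-(pivaloyloxy)phenyl]-2,3-dihydro-1-benzofuran-3,5-dicarboxylate | COC(=O)c1cc(OC)c2c(c1)[C@H](C(=O)OC)[C@@H](c1ccc(OC(=O)C(C)(C)C)c(OC)c1)O2
F10 | step 7 | methyl (2S,3R)-3-(hydroxymethyl)-7-methoxy-2-[3-methoxy-4-(pivaloyloxy)phenyl]-2,3-dihydro-1-benzofuran-5-carboxylate | COC(=O)c1cc(OC)c2c(c1)[C@H](CO)[C@@H](c1ccc(OC(=O)C(C)(C)C)c(OC)c1)O2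
A1 | direct plan | (S)-4-benzyl-3-{[4-(methoxycarbonyl)furan-2-yl]acetyl}-1,3-oxazolidin-2-one | COC(=O)c1coc(CC(=O)N2[C@@H](Cc3ccccc3)COC2=O)c1
A2 | direct plan | 4-formyl-2-methoxyphenyl acetate (vanillin acetate) | CC(=O)Oc1ccc(C=O)cc1OC
A3 | direct plan | (S)-4-benzyl-3-{(2R,3S)-3-(4-acetoxy-3-methoxyphenyl)-3-hydroxy-2-[4-(methoxycarbonyl)furan-2-yl]propanoyl}-1,3-oxazolidin-2-one | COC(=O)c1coc([C@@H]([C@H](O)c2ccc(OC(C)=O)c(OC)c2)C(=O)N2[C@@H](Cc3ccccc3)COC2=O)c1
A4 | direct plan | methyl 5-[(1S,2R)-1-(ethynyloxy)-1-{3-methoxy-4-[(triisopropylsilyl)oxy]phenyl}-3-[(triisopropylsilyl)oxy]propan-2-yl]furan-3-carboxylate | COC(=O)c1coc([C@@H]([C@H](OC#C)c2ccc(O[Si](C(C)C)(C(C)C)C(C)C)c(OC)c2)CO[Si](C(C)C)(C(C)C)C(C)C)c1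
A5 | direct plan | methyl (2S,3R)-7-hydroxy-2-{3-methoxy-4-[(triisopropylsilyl)oxy]phenyl}-3-{[(triisopropylsilyl)oxy]methyl}-2,3-dihydro-1-benzofuran-5-carboxylate | COC(=O)c1cc(O)c2c(c1)[C@H](CO[Si](C(C)C)(C(C)C)C(C)C)[C@@H](c1ccc(O[Si](C(C)C)(C(C)C)C(C)C)c(OC)c1)O2
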